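**Strategy.** Ring A is made last, from a 2-pyrone. In the target, the ring A carbon bonded to the ester carbonyl of the seven-membered ring sits next to the ring A carbon bonded to the diaryl ether oxygen. These two links to ring B are therefore used as a ready-made tether between a diene and a dienophile. The precursor 22 is a ring B aryl 2-butynoate whose neighbouring oxygen carries a 4-(methoxymethoxy)-5-methoxy-2-pyron-3-yl group. Heating should add the ynoate across pyrone C3–C6 and expel CO2, which forms ring A and the seven-membered ring in one operation. Acidolysis and an enzymatic resolution of the lactol finish the synthesis.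

Key step: step 15

Assumption: the lactol carbon, the only stereocentre, can epimerise through the ring-opened aldehyde–acid. It is taken to be configurationally stable in neutral, anhydrous, aprotic media and as a solid, so it is set last and the target is isolated without base, water or heat.

Remark: ring B is numbered as the benzoate (C1 carboxyl, C2 OH, C3 methyl, C4 oxygen of the depsidone ester, C5 oxygen of the diaryl ether, C6 formyl or lactol carbon). Pyrone positions follow 2H-pyran-2-one. Compounds 2, 3, 4, 15, 16 and 17 are E/Z mixtures whose geometry is lost later; 16, 17, 23 and 26 are racemic.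

Step 1
Reactants: 1 methyl methoxyacetate
Product: 3 methyl 2,3-dimethoxyacrylate, via sodium enolate 2 (not isolated)
Conditions: NaH, HCO2Me, THF, 0 °C to rt; then Me2SO4, DMF, rt
Reagents that add atoms: methyl formate, COC=O; dimethyl sulfate, COS(=O)(=O)OC
Why: Crossed Claisen condensation with non-enolisable methyl formate gives the stabilised sodium formyl enolate, which the hard electrophile Me2SO4 methylates on oxygen in a dipolar solvent.

Step 2
Reactants: 3 methyl 2,3-dimethoxyacrylate
Product: 4 2,3-dimethoxyacrylic acid
Conditions: LiOH, THF/H2O, rt; then 1 M HCl to pH 3, 0 °C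
Reagents that add atoms: lithium hydroxide, [Li+].[OH-]
Why: Saponification of the methyl ester, with cold and careful acidification so that the enol ether is not hydrolysed.

Step 3
Reactants: 5 2,4-dihydroxy-3-methylbenzoic acid
Product: 7 2,4,5-trihydroxy-3-methylbenzoic acid, via aryl sulfate 6 (not isolated)
Conditions: K2S2O8, aq. NaOH, 0 to 20 °C, Ar; then HCl, 80 °C
Reagents that add atoms: potassium peroxodisulfate, [K+].[K+].[O-]S(=O)(=O)OOS([O-])(=O)=O
Why: Elbs persulfate oxidation, in which the phenoxide attacks a peroxide oxygen through C5 (para to the 2-hydroxyl and the only open activated position), followed by acid hydrolysis of the aryl sulfate.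

Step 4
Reactants: 7 2,4,5-trihydroxy-3-methylbenzoic acid
Product: 8 tert-butyl 2,4,5-trihydroxy-3-methylbenzoate
Conditions: tert-butyl 2,2,2-trichloroacetimidate, THF, rt, Ar
Reagents that add atoms: tert-butyl 2,2,2-trichloroacetimidate, CC(C)(C)OC(=N)C(Cl)(Cl)Cl
Why: Imidate esterification, in which the carboxylic acid protonates the imidate and takes up the tert-butyl cation, needs no base, so the oxidation-prone triol is spared and the phenols stay free.

Step 5
Reactants: 8 tert-butyl 2,4,5-trihydroxy-3-methylbenzoate
Product: 9 tert-butyl 4-(allyloxy)-2,5-dihydroxy-3-methylbenzoate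
Conditions: allyl bromide (1.05 equiv), Li2CO3, DMF, 40 °C, Ar
Reagents that add atoms: allyl bromide, C=CCBr
Why: Williamson etherification under a weak base goes to the 4-hydroxyl, which is para to the ester, not hydrogen-bonded and therefore the most acidic phenol, while the 2-hydroxyl is chelated by the ester and the 5-hydroxyl is the less acidic catechol oxygen.

Step 6
Reactants: 9 tert-butyl 4-(allyloxy)-2,5-dihydroxy-3-methylbenzoate
Product: 10 tert-butyl 4-(allyloxy)-6-formyl-2,5-dihydroxy-3-methylbenzoate
Conditions: MgCl2, Et3N, (CH2O)n, MeCN, 80 °C, Ar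
Reagents that add atoms: paraformaldehyde (as formaldehyde), C=O
Why: Magnesium-mediated ortho-formylation (phenoxide-directed hydroxymethylation, then hydride transfer to formaldehyde) can only reach C6, the single free position ortho to the 5-hydroxyl.

Step 7
Reactants: 10 tert-butyl 4-(allyloxy)-6-formyl-2,5-dihydroxy-3-methylbenzoate; 11 tert-butyl bromoacetate
Product: 12 tert-butyl 4-(allyloxy)-5-(2-tert-butoxy-2-oxoethoxy)-6-formyl-2-hydroxy-3-methylbenzoate
Conditions: K2CO3 (1.1 equiv), DMF, 0 °C to rt
Reagents that add atoms: none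
Why: Williamson etherification of the 5-hydroxyl, which the ortho-formyl group makes the more acidic phenol, while the hindered salicylate hydroxyl stays protonated with one equivalent of base and the low temperature prevents aldol closure to a benzofuran.

Step 8
Reactants: 12 tert-butyl 4-(allyloxy)-5-(2-tert-butoxy-2-oxoethoxy)-6-formyl-2-hydroxy-3-methylbenzoate
Product: 13 the dimethyl acetal of 12
Conditions: HC(OMe)3, MeOH, PPTS (cat.), rt
Reagents that add atoms: trimethyl orthoformate, COC(OC)OC; methanol, CO
Why: Acid-catalysed acetalisation driven by the orthoformate masks the aldehyde, which would otherwise capture the ester enolate of step 10 in a five-membered aldol.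

Step 9
Reactants: 13 the dimethyl acetal of 12
Product: 14 the 2-O-methoxymethyl ether of 13
Conditions: MOMCl, iPr2NEt, NaI (cat.), CH2Cl2, 40 °C
Reagents that add atoms: chloromethyl methyl ether, COCCl
Why: O-alkylation of the last free (hydrogen-bonded) phenol under amine base with iodide catalysis, so that this oxygen cannot be acylated in step 10 and the acetal is untouched.

Step 10
Reactants: 14 the 2-O-methoxymethyl ether of 13; 4 2,3-dimethoxyacrylic acid
Product: 16 β-keto ester carrying the 2,3-dimethoxyacryloyl group on the aryloxyacetate carbon, via 2,3-dimethoxyacryloyl chloride 15 (not isolated)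
Conditions: 4, (COCl)2, DMF (cat.), CH2Cl2, 0 °C to rt, evaporate; 14, LiN(SiMe3)2 (2.2 equiv), THF, −78 °C, then 15, −78 to −40 °C; aq. NH4Cl
Reagents that add atoms: none
Why: Claisen-type C-acylation of the lithium ester enolate by an acid chloride, which reacts only at the acyl carbon and not by substitution at the β-methoxy carbon, with the second equivalent of base storing the product as its enolate; the new carbon is racemic and becomes sp2 in step 11.

Step 11
Reactants: 16 β-keto ester
Product: 18 tert-butyl 4-(allyloxy)-6-formyl-5-[(4-hydroxy-5-methoxy-2-oxo-2H-pyran-3-yl)oxy]-2-(methoxymethoxy)-3-methylbenzoate, via formyl enol 17 (not isolated)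
Conditions: 1 M HCl, THF, 0 °C to rt; then xylene, 130 °C
Reagents that add atoms: water, O
Why: Dilute acid hydrolyses the enol ether and the dimethyl acetal but not the MOM ether or the tert-butyl esters, and heating then expels tert-butanol from the β-keto tert-butyl ester to give an acylketene that the formyl enol hydroxyl traps (acylketene lactonisation) to close the 4-hydroxy-2-pyrone, a path closed to the aryl tert-butyl ester.

Step 12
Reactants: 18 the 4-hydroxy-2-pyrone
Product: 19 tert-butyl 4-(allyloxy)-6-formyl-5-{[5-methoxy-4-(methoxymethoxy)-2-oxo-2H-pyran-3-yl]oxy}-2-(methoxymethoxy)-3-methylbenzoate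
Conditions: MOMCl, iPr2NEt, CH2Cl2, 0 °C
Reagents that add atoms: chloromethyl methyl ether, COCCl
Why: O-alkylation of the acidic 4-hydroxy-2-pyrone (a vinylogous carboxylic acid) by the hard oxocarbenium electrophile at the 4-oxygen, as is usual for this class, with carbon alkylation blocked because C3 and C5 are substituted.

Step 13
Reactants: 19 the allyl ether
Product: 20 tert-butyl 6-formyl-4-hydroxy-5-{[5-methoxy-4-(methoxymethoxy)-2-oxo-2H-pyran-3-yl]oxy}-2-(methoxymethoxy)-3-methylbenzoate
Conditions: Pd(PPh3)4 (cat.), 4-MeC6H4SO2Na, THF/MeOH, rt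
Reagents that add atoms: none
Why: Tsuji–Trost deallylation, in which zerovalent palladium ionises the aryl allyl ether and the sulfinate traps the allyl fragment, runs under neutral conditions that spare the aldehyde, pyrone, MOM groups and tert-butyl ester and keep the freed phenol from attacking the neighbouring pyrone carbonyl.

Step 14
Reactants: 20 the free 4-phenol; 21 2-butynoic acid
Product: 22 tert-butyl 4-(but-2-ynoyloxy)-6-formyl-5-{[5-methoxy-4-(methoxymethoxy)-2-oxo-2H-pyran-3-yl]oxy}-2-(methoxymethoxy)-3-methylbenzoate
Conditions: DCC, DMAP (cat.), CH2Cl2, 0 °C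
Reagents that add atoms: none
Why: Steglich esterification of the only free hydroxyl, kept cold and with little DMAP so that the catalyst does not add to the ynoate.

Step 15
Reactants: 22 the pyrone–ynoate precursor
Product: 24 tert-butyl 6-formyl-3-methoxy-4,8-bis(methoxymethoxy)-1,9-dimethyl-11-oxo-11H-dibenzo[b,e][1,4]dioxepine-7-carboxylate, via bridged lactone cycloadduct 23 (not isolated)
Conditions: 1,2-dichlorobenzene (0.01 M), 150 °C, Ar
Reagents that add atoms: none
Why: Proposed new method: a thermal normal-demand [4+2] cycloaddition between the electron-rich 3,4,5-trioxygenated 2-pyrone (diene C3–C6) and the electron-poor aryl ynoate should give the 2-oxabicyclo[2.2.2]octadienone 23, which loses CO2 by retro-[4+2] to leave ring A aromatic; the closest known reaction type is the intramolecular 2-pyrone–alkyne Diels–Alder reaction with CO2 extrusion that gives fused benzoates. Ring A closes by the cycloaddition itself (bonds pyrone C3 to the carbonyl-bearing alkyne carbon and pyrone C6 to the methyl-bearing alkyne carbon), and the seven-membered ring closes in the same event because the five-atom tether (ether oxygen, ring B C5 and C4, ester oxygen, carbonyl carbon) ends on C3 and on the alkyne carbon that bonds to it. No stereocentre is formed, since the bridgeheads of 23 are lost on aromatisation. The selectivity needed is regiochemical and is secured by the tether, because only the carbonyl-bearing alkyne carbon can reach C3; this agrees with the polarisation (nucleophilic C6 to the ynoate β-carbon) and places the methyl group next to the ring A hydrogen. High dilution disfavours reaction between molecules, the ortho-phenylene unit holds diene and dienophile close once the aryl ester reaches its s-trans rotamer, and CO2 loss makes the step irreversible.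

Step 16
Reactants: 24 the protected depsidone
Product: 26 racemic lactol, via open aldehyde acid 25 (not isolated)
Conditions: TFA/CH2Cl2/H2O (10:10:1), 0 °C to rt
Reagents that add atoms: none
Why: Acidolysis removes the tert-butyl ester and both MOM ethers, water intercepts the formaldehyde released, and the ortho-formyl benzoic acid closes to the five-membered lactol by ring–chain tautomerism, while the aryl ester of the seven-membered ring is stable to acid.

Step 17
Reactants: 26 racemic lactol
Product: 27 (R)-lactol acetate
Conditions: vinyl acetate, immobilised Burkholderia cepacia lipase, Et3N (cat.), toluene/THF, 30 °C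
Reagents that add atoms: vinyl acetate, C=COC(C)=O
Why: Lipase-catalysed dynamic kinetic resolution, in which the enzyme acetylates one lactol enantiomer irreversibly while the other racemises through the open aldehyde–acid; the enzyme active site sets the stereocentre, the lipase used being the one a screen (this enzyme first) shows to give the (R)-acetate, and the hindered, hydrogen-bonded phenols are poor substrates.

Step 18
Reactants: 27 (R)-lactol acetate
Product: 28 target, (R)-lactol
Conditions: n-BuOH, immobilised Burkholderia cepacia lipase, anhydrous MTBE, rt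
Reagents that add atoms: none
Why: Lipase-catalysed alcoholysis cleaves the acetyl C–O bond and not the bond at the stereocentre, so (R) is retained, and the neutral, water-free medium avoids ring opening and racemisation; the enzyme accepts the acetate enantiomer it formed.

**Compound list**

1 | methyl methoxyacetate | COCC(=O)OC | starting material
2 | sodium 2,3-dimethoxy-3-oxoprop-1-en-1-olate (E/Z) | [Na+].[O-]C=C(OC)C(=O)OC | intermediate
3 | methyl 2,3-dimethoxyacrylate (E/Z) | COC=C(OC)C(=O)OC | intermediate
4 | 2,3-dimethoxyacrylic acid (E/Z) | COC=C(OC)C(=O)O | intermediate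
5 | 2,4-dihydroxy-3-methylbenzoic acid | Cc1c(O)ccc(C(=O)O)c1O | starting material
6 | 2,4-dihydroxy-3-methyl-5-(sulfooxy)benzoic acid (present as its salt) | Cc1c(O)c(OS(=O)(=O)O)cc(C(=O)O)c1O | intermediate
7 | 2,4,5-trihydroxy-3-methylbenzoic acid | Cc1c(O)c(O)cc(C(=O)O)c1O | intermediate
8 | tert-butyl 2,4,5-trihydroxy-3-methylbenzoate | Cc1c(O)c(O)cc(C(=O)OC(C)(C)C)c1O | intermediate
9 | tert-butyl 4-(allyloxy)-2,5-dihydroxy-3-methylbenzoate | C=CCOc1c(C)c(O)c(C(=O)OC(C)(C)C)cc1O | intermediate
10 | tert-butyl 4-(allyloxy)-6-formyl-2,5-dihydroxy-3-methylbenzoate | C=CCOc1c(C)c(O)c(C(=O)OC(C)(C)C)c(C=O)c1O | intermediate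
11 | tert-butyl bromoacetate | BrCC(=O)OC(C)(C)C | starting material
12 | tert-butyl 4-(allyloxy)-5-(2-tert-butoxy-2-oxoethoxy)-6-formyl-2-hydroxy-3-methylbenzoate | C=CCOc1c(C)c(O)c(C(=O)OC(C)(C)C)c(C=O)c1OCC(=O)OC(C)(C)C | intermediate
13 | tert-butyl 4-(allyloxy)-5-(2-tert-butoxy-2-oxoethoxy)-6-(dimethoxymethyl)-2-hydroxy-3-methylbenzoate | C=CCOc1c(C)c(O)c(C(=O)OC(C)(C)C)c(C(OC)OC)c1OCC(=O)OC(C)(C)C | intermediate
14 | tert-butyl 4-(allyloxy)-5-(2-tert-butoxy-2-oxoethoxy)-6-(dimethoxymethyl)-2-(methoxymethoxy)-3-methylbenzoate | C=CCOc1c(C)c(OCOC)c(C(=O)OC(C)(C)C)c(C(OC)OC)c1OCC(=O)OC(C)(C)C | intermediate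
15 | 2,3-dimethoxyacryloyl chloride (E/Z) | COC=C(OC)C(Cl)=O | intermediate
16 | tert-butyl 4-(allyloxy)-5-[(1-tert-butoxy-4,5-dimethoxy-1,3-dioxopent-4-en-2-yl)oxy]-6-(dimethoxymethyl)-2-(methoxymethoxy)-3-methylbenzoate (racemic, E/Z) | C=CCOc1c(C)c(OCOC)c(C(=O)OC(C)(C)C)c(C(OC)OC)c1OC(C(=O)OC(C)(C)C)C(=O)C(OC)=COC | intermediate
17 | tert-butyl 4-(allyloxy)-5-[(1-tert-butoxy-5-hydroxy-4-methoxy-1,3-dioxopent-4-en-2-yl)oxy]-6-formyl-2-(methoxymethoxy)-3-methylbenzoate (racemic, formyl enol) | C=CCOc1c(C)c(OCOC)c(C(=O)OC(C)(C)C)c(C=O)c1OC(C(=O)OC(C)(C)C)C(=O)C(OC)=CO | intermediate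
18 | tert-butyl 4-(allyloxy)-6-formyl-5-[(4-hydroxy-5-methoxy-2-oxo-2H-pyran-3-yl)oxy]-2-(methoxymethoxy)-3-methylbenzoate | C=CCOc1c(C)c(OCOC)c(C(=O)OC(C)(C)C)c(C=O)c1Oc1c(O)c(OC)coc1=O | intermediate
19 | tert-butyl 4-(allyloxy)-6-formyl-5-{[5-methoxy-4-(methoxymethoxy)-2-oxo-2H-pyran-3-yl]oxy}-2-(methoxymethoxy)-3-methylbenzoate | C=CCOc1c(C)c(OCOC)c(C(=O)OC(C)(C)C)c(C=O)c1Oc1c(OCOC)c(OC)coc1=O | intermediate
20 | tert-butyl 6-formyl-4-hydroxy-5-{[5-methoxy-4-(methoxymethoxy)-2-oxo-2H-pyran-3-yl]oxy}-2-(methoxymethoxy)-3-methylbenzoate | Oc1c(C)c(OCOC)c(C(=O)OC(C)(C)C)c(C=O)c1Oc1c(OCOC)c(OC)coc1=O | intermediate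
21 | 2-butynoic acid | CC#CC(=O)O | starting material
22 | tert-butyl 4-(but-2-ynoyloxy)-6-formyl-5-{[5-methoxy-4-(methoxymethoxy)-2-oxo-2H-pyran-3-yl]oxy}-2-(methoxymethoxy)-3-methylbenzoate | CC#CC(=O)Oc1c(C)c(OCOC)c(C(=O)OC(C)(C)C)c(C=O)c1Oc1c(OCOC)c(OC)coc1=O | intermediate
23 | bridged cycloadduct: 2-oxabicyclo[2.2.2]octa-5,7-dien-3-one with pyrone C3 and C6 as bridgeheads, spanned by the seven-membered lactone to ring B (racemic) | O=C1OC2C(OC)=C(OCOC)C1(Oc3c(C=O)c(C(=O)OC(C)(C)C)c(OCOC)c(C)c3OC4=O)C4=C2C | intermediate
24 | tert-butyl 6-formyl-3-methoxy-4,8-bis(methoxymethoxy)-1,9-dimethyl-11-oxo-11H-dibenzo[b,e][1,4]dioxepine-7-carboxylate | COc1cc(C)c2c(c1OCOC)Oc1c(c(C)c(OCOC)c(C(=O)OC(C)(C)C)c1C=O)OC2=O | intermediate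
25 | 6-formyl-4,8-dihydroxy-3-methoxy-1,9-dimethyl-11-oxo-11H-dibenzo[b,e][1,4]dioxepine-7-carboxylic acid | COc1cc(C)c2c(c1O)Oc1c(c(C)c(O)c(C(=O)O)c1C=O)OC2=O | intermediate
26 | racemic lactol (25 closed between the C7 carboxyl and the C6 formyl carbon as a 3-hydroxyphthalide) | COc1cc(C)c2c(c1O)Oc1c(c(C)c(O)c3c1C(O)OC3=O)OC2=O | intermediate
27 | (R)-lactol acetate (acetoxy group on the lactol carbon, R) | COc1cc(C)c2c(c1O)Oc1c(c(C)c(O)c3c1[C@H](OC(C)=O)OC3=O)OC2=O | intermediate
28 | CNP0211607.1, the (R)-lactol | COc1cc(C)c2c(c1O)Oc1c(c(C)c(O)c3c1[C@H](O)OC3=O)OC2=O | target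

**Step count and risk**

Total: 18 steps. Longest linear sequence: 16 steps (steps 3 to 18, from 5); steps 1 and 2 make the side fragment that joins at step 10.

Steps most likely to fail:

1. Step 15. On heating, 22 may decompose or react between molecules before the aryl ester reaches the rotamer that lets the tether fold, so that ring A is never formed. The fallback uncouples cycloaddition from ring closure and uses known chemistry; it sets out from 19 and 21. Acid 21 is esterified with allyl alcohol (DCC, DMAP) to allyl but-2-ynoate F1. Pyrone 19 and excess F1 are heated (1,2-dichlorobenzene, 160 °C) in an intermolecular 2-pyrone–alkynoate Diels–Alder reaction with loss of CO2. The polarisation (pyrone C6 to the ynoate β-carbon) should favour the diaryl ether allyl benzoate F2, and the regioisomer is removed by chromatography. Pd(PPh3)4 with 4-MeC6H4SO2Na removes the allyl ether and the allyl ester together to give the hydroxy acid F3. Carbodiimide lactonisation at high dilution (EDC, DMAP, CH2Cl2) closes the seven-membered aryl ester and returns to the route at 24.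

2. Step 17. The enzyme may acylate the bulky polycyclic lactol slowly or with poor discrimination between its enantiomers, or racemisation may be too slow for a dynamic process. The fallback replaces enzymatic selection by chromatographic resolution and sets out from 26. Exhaustive acetylation (Ac2O, pyridine, 0 °C) gives the racemic triacetate F4, in which the lactol carbon is fixed as an acylal. Preparative chromatography on a chiral stationary phase separates the (R)-triacetate F5 from the (S)-triacetate F6, which is set aside. Lipase-catalysed butanolysis under the conditions of step 18 removes the three acetyl groups and returns to the route at 28.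

3. Step 10. C-acylation of the hindered enolate may be incomplete, or acylation may go to oxygen or occur twice. The fallback builds the side chain in two stages and sets out from 14. The lithium enolate (LiN(SiMe3)2, THF, −78 °C) is acylated with methoxyacetyl chloride, a small electrophile without a competing conjugate position, to give the methoxyacetyl β-keto ester F7. Its dianion (LiN(iPr)2, 2.2 equiv, THF, −78 °C) is formylated at the methoxy-bearing carbon with ethyl formate to give the hydroxymethylene β-keto ester F8, with the acetal still in place. Treatment with 1 M HCl in THF removes the acetal and returns to the route at 17, the intermediate of step 11.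

**Further compounds**

F1 | step 15 | allyl but-2-ynoate | CC#CC(=O)OCC=C
F2 | step 15 | allyl 2-[6-(allyloxy)-3-(tert-butoxycarbonyl)-2-formyl-4-(methoxymethoxy)-5-methylphenoxy]-4-methoxy-3-(methoxymethoxy)-6-methylbenzoate | COc1cc(C)c(C(=O)OCC=C)c(Oc2c(OCC=C)c(C)c(OCOC)c(C(=O)OC(C)(C)C)c2C=O)c1OCOC
F3 | step 15 | 2-[3-(tert-butoxycarbonyl)-2-formyl-6-hydroxy-4-(methoxymethoxy)-5-methylphenoxy]-4-methoxy-3-(methoxymethoxy)-6-methylbenzoic acid | COc1cc(C)c(C(=O)O)c(Oc2c(O)c(C)c(OCOC)c(C(=O)OC(C)(C)C)c2C=O)c1OCOC
F4 | step 17 | racemic triacetate of 26 (both phenols and the lactol hydroxyl acetylated) | COc1cc(C)c2c(c1OC(C)=O)Oc1c(c(C)c(OC(C)=O)c3c1C(OC(C)=O)OC3=O)OC2=O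
F5 | step 17 | (R)-triacetate | COc1cc(C)c2c(c1OC(C)=O)Oc1c(c(C)c(OC(C)=O)c3c1[C@H](OC(C)=O)OC3=O)OC2=O
F6 | step 17 | (S)-triacetate | COc1cc(C)c2c(c1OC(C)=O)Oc1c(c(C)c(OC(C)=O)c3c1[C@@H](OC(C)=O)OC3=O)OC2=O
F7 | step 10 | tert-butyl 4-(allyloxy)-5-[(1-tert-butoxy-4-methoxy-1,3-dioxobutan-2-yl)oxy]-6-(dimethoxymethyl)-2-(methoxymethoxy)-3-methylbenzoate (racemic) | C=CCOc1c(C)c(OCOC)c(C(=O)OC(C)(C)C)c(C(OC)OC)c1OC(C(=O)OC(C)(C)C)C(=O)COC
F8 | step 10 | tert-butyl 4-(allyloxy)-5-[(1-tert-butoxy-5-hydroxy-4-methoxy-1,3-dioxopent-4-en-2-yl)oxy]-6-(dimethoxymethyl)-2-(methoxymethoxy)-3-methylbenzoate (racemic) | C=CCOc1c(C)c(OCOC)c(C(=O)OC(C)(C)C)c(C(OC)OC)c1OC(C(=O)OC(C)(C)C)C(=O)C(OC)=CO
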